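**Strategy.** Everything rests on cutting C11–C12, the bond between the side-chain methine on ring carbon C4 (it carries the C18 hydroxymethyl) and the first chain methylene. C11 sits alpha to an oxygenated carbon (C18) and C12–C14 is a plain chain that can hide an alkene, so the bond is made by an Ireland–Claisen rearrangement: the tetralin-4-ylacetic acid is esterified through C18 with a syn-aldol-derived (3R,4R)-allylic alcohol that already holds C15, and the [3,3] shift of its (E)-silyl ketene acetal trades the temporary C14–O bond for C11–C12 while relaying the C14 configuration to C11. Carboxyl reduction and one hydrogenation finish the target.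

Key step: step 14

Remarks: Atoms are named by serrulatane numbering of the target. Ring: C1 (CH–CH3), C2, C3, C4 (CH bearing the chain), aromatic C4a, C5 (H), C6 (bears C19 = CO2H), C7 (OH), C8 (OH), C8a. Chain: C11 (CH, bears C18 = CH2OH), C12–C14 (CH2), C15 (CH–CH3), C16 (CH2OH). Compounds that supply skeletal carbons are numbered reactants and are not repeated under "Reagents that add atoms".

Assumption: ketene silyl acetal 16 is taken as purchasable (otherwise one step from tert-butyl acetate, LDA and TBSCl). The enantiomer of the iridium catalyst in step 6 is the one that delivers the (R)-acid.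

**Route**

Step 1
Reactants: 1 (S)-4-benzyl-3-propanoyl-1,3-oxazolidin-2-one; 2 acrolein
Product: 4 (S)-4-benzyl-3-[(2S,3R)-3-hydroxy-2-methylpent-4-enoyl]-1,3-oxazolidin-2-one, via Z-dibutylboron enolate 3 (not isolated)
Conditions: Bu2BOTf, i-Pr2NEt, CH2Cl2, 0 °C; 2, −78 → 0 °C; pH 7 buffer, MeOH, 30% H2O2, 0 °C
Reagents that add atoms: none
Why: Evans syn-aldol reaction: the Z-boron enolate adds through a closed chair (Zimmerman–Traxler) transition state on the face opposite the benzyl group of the auxiliary, setting the methyl stereocentre (later C15) and the syn carbinol (later the sacrificial C14) in one step.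

Step 2
Reactants: 4 (S)-4-benzyl-3-[(2S,3R)-3-hydroxy-2-methylpent-4-enoyl]-1,3-oxazolidin-2-one
Product: 5 (2R,3R)-2-methylpent-4-ene-1,3-diol
Conditions: LiBH4, MeOH (1 equiv), THF, 0 °C
Reagents that add atoms: none
Why: Hydride cleavage of the N-acyl oxazolidinone (reductive auxiliary removal) gives the 1,3-diol without epimerisation and returns the auxiliary.

Step 3
Reactants: 5 (2R,3R)-2-methylpent-4-ene-1,3-diol
Product: 6 (2R,3R)-1-[(tert-butyldimethylsilyl)oxy]-2-methylpent-4-en-3-ol
Conditions: TBSCl (1.05 equiv), imidazole, CH2Cl2, −20 → 0 °C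
Reagents that add atoms: tert-butyldimethylsilyl chloride, CC(C)(C)[Si](C)(C)Cl
Why: Silylation is kinetically selective for the primary hydroxyl over the hindered secondary allylic one, which stays free for esterification.

Step 4
Reactants: 7 1-(2,3-dihydroxyphenyl)ethan-1-one
Product: 8 1-[2,3-bis(benzyloxy)phenyl]ethan-1-one
Conditions: BnBr, K2CO3, DMF, 60 °C
Reagents that add atoms: benzyl bromide, BrCc1ccccc1
Why: Williamson etherification of both phenols gives benzyl ethers that are expected to survive every later step and to fall off in the final hydrogenolysis.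

Step 5
Reactants: 8 1-[2,3-bis(benzyloxy)phenyl]ethan-1-one; 9 (2-carboxyethyl)triphenylphosphonium bromide
Product: 11 (E)-4-[2,3-bis(benzyloxy)phenyl]pent-3-enoic acid, via carboxylate ylide 10 (not isolated)
Conditions: 9, NaHMDS (2 equiv), THF, 0 °C; 8, 0 °C → rt; aq HCl work-up; recrystallisation
Reagents that add atoms: none
Why: Wittig olefination of the methyl ketone by the carboxylate-bearing ylide gives the β,γ-unsaturated acid, the E isomer (aryl trans to the CH2CO2H arm) being favoured and purified by crystallisation.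

Step 6
Reactants: 11 (E)-4-[2,3-bis(benzyloxy)phenyl]pent-3-enoic acid
Product: 12 (R)-4-[2,3-bis(benzyloxy)phenyl]pentanoic acid
Conditions: Ir–SIPHOX (chiral spiro phosphine–oxazoline) catalyst (1 mol%), H2 (6 atm), Et3N (0.5 equiv), MeOH, rt
Reagents that add atoms: none
Why: Carboxylate-directed iridium-catalysed asymmetric hydrogenation of the trisubstituted β,γ-unsaturated acid delivers H2 to one enantioface and sets the (R)-benzylic methyl stereocentre (C1 of the target), with benzyl ethers inert to the homogeneous catalyst.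

Step 7
Reactants: 12 (R)-4-[2,3-bis(benzyloxy)phenyl]pentanoic acid
Product: 14 (4R)-5,6-bis(benzyloxy)-4-methyl-3,4-dihydronaphthalen-1(2H)-one, via acid chloride 13 (not isolated)
Conditions: (COCl)2, cat. DMF, CH2Cl2, 0 °C → rt; evaporate; (CF3)2CHOH, rt
Reagents that add atoms: none
Why: Intramolecular Friedel–Crafts acylation of the acid chloride in the strongly ionising solvent closes the six-membered ring at the only free ortho position, which is para to the 3-benzyloxy group.

Step 8
Reactants: 14 (4R)-5,6-bis(benzyloxy)-4-methyl-3,4-dihydronaphthalen-1(2H)-one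
Product: 15 (4R)-5,6-bis(benzyloxy)-4-methyl-1,2,3,4-tetrahydronaphthalen-1-ol (mixture of C1 epimers)
Conditions: NaBH4, THF–MeOH, 0 °C
Reagents that add atoms: none
Why: Hydride reduction of the aryl ketone gives the benzylic alcohol as an epimer mixture, which is acceptable because the next step ionises this centre.

Step 9
Reactants: 15 (4R)-5,6-bis(benzyloxy)-4-methyl-1,2,3,4-tetrahydronaphthalen-1-ol; 16 tert-butyl[(1-tert-butoxyethenyl)oxy]dimethylsilane
Product: 17 tert-butyl 2-[(1S,4R)-5,6-bis(benzyloxy)-4-methyl-1,2,3,4-tetrahydronaphthalen-1-yl]acetate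
Conditions: 16 (2.5 equiv), TMSOTf (10 mol%), CH2Cl2, −78 → −30 °C
Reagents that add atoms: none
Why: Lewis-acid ionisation of either epimer of 15 gives one p-alkoxy-stabilised benzylic cation (SN1, Mukaiyama-type alkylation) whose half-chair is fixed by the C1 methyl, held pseudoaxial by the peri C8 benzyloxy group, so that the ketene acetal should attack axially on the opposite face and set (S)-C4 trans to the methyl.

Step 10
Reactants: 17 tert-butyl 2-[(1S,4R)-5,6-bis(benzyloxy)-4-methyl-1,2,3,4-tetrahydronaphthalen-1-yl]acetate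
Product: 18 tert-butyl 2-[(1S,4R)-5,6-bis(benzyloxy)-7-bromo-4-methyl-1,2,3,4-tetrahydronaphthalen-1-yl]acetate
Conditions: NBS, MeCN, 0 °C → rt, dark
Reagents that add atoms: N-bromosuccinimide, O=C1CCC(=O)N1Br
Why: Electrophilic aromatic bromination should go to C6, ortho to the coplanar C7 benzyloxy group and para to the C8a alkyl carbon, whereas C5 is only para to the twisted C8 ether and is shielded by the peri C4 substituent.

Step 11
Reactants: 18 tert-butyl 2-[(1S,4R)-5,6-bis(benzyloxy)-7-bromo-4-methyl-1,2,3,4-tetrahydronaphthalen-1-yl]acetate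
Product: 19 benzyl (5R,8S)-3,4-bis(benzyloxy)-8-(2-tert-butoxy-2-oxoethyl)-5-methyl-5,6,7,8-tetrahydronaphthalene-2-carboxylate
Conditions: Pd(OAc)2 (5 mol%), Xantphos (6 mol%), CO (1 atm), BnOH, Et3N, toluene, 90 °C
Reagents that add atoms: carbon monoxide, [C-]#[O+]; benzyl alcohol, OCc1ccccc1
Why: Palladium-catalysed alkoxycarbonylation of the aryl bromide (oxidative addition, CO insertion, alcoholysis) installs C19 as the benzyl ester without touching the tert-butyl ester.

Step 12
Reactants: 19 benzyl (5R,8S)-3,4-bis(benzyloxy)-8-(2-tert-butoxy-2-oxoethyl)-5-methyl-5,6,7,8-tetrahydronaphthalene-2-carboxylate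
Product: 20 2-[(1S,4R)-5,6-bis(benzyloxy)-7-[(benzyloxy)carbonyl]-4-methyl-1,2,3,4-tetrahydronaphthalen-1-yl]acetic acid
Conditions: TFA–CH2Cl2 (1:4), 0 °C → rt
Reagents that add atoms: none
Why: Acidolysis of the tert-butyl ester (loss of isobutene) frees the C18 carboxyl while the benzyl ester and aryl benzyl ethers tolerate brief TFA exposure.

Step 13
Reactants: 20 2-[(1S,4R)-5,6-bis(benzyloxy)-7-[(benzyloxy)carbonyl]-4-methyl-1,2,3,4-tetrahydronaphthalen-1-yl]acetic acid; 6 (2R,3R)-1-[(tert-butyldimethylsilyl)oxy]-2-methylpent-4-en-3-ol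
Product: 21 (3R,4R)-5-[(tert-butyldimethylsilyl)oxy]-4-methylpent-1-en-3-yl 2-[(1S,4R)-5,6-bis(benzyloxy)-7-[(benzyloxy)carbonyl]-4-methyl-1,2,3,4-tetrahydronaphthalen-1-yl]acetate
Conditions: DCC, DMAP (cat.), CH2Cl2, 0 °C → rt
Reagents that add atoms: none
Why: Steglich esterification joins the acid to the hindered secondary allylic alcohol under neutral conditions that leave the silyl ether and all stereocentres intact.

Step 14
Reactants: 21 (3R,4R)-5-[(tert-butyldimethylsilyl)oxy]-4-methylpent-1-en-3-yl 2-[(1S,4R)-5,6-bis(benzyloxy)-7-[(benzyloxy)carbonyl]-4-methyl-1,2,3,4-tetrahydronaphthalen-1-yl]acetate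
Product: 24 (2S,4E,6S)-2-[(1S,4R)-5,6-bis(benzyloxy)-7-[(benzyloxy)carbonyl]-4-methyl-1,2,3,4-tetrahydronaphthalen-1-yl]-7-[(tert-butyldimethylsilyl)oxy]-6-methylhept-4-enoic acid, via E-silyl ketene acetal 22 (not isolated), via trimethylsilyl ester 23 (not isolated)
Conditions: LDA, THF, −78 °C; TMSCl–Et3N, −78 °C → rt, then 50 °C; 1 M HCl (aq), 0 °C
Reagents that add atoms: none
Why: LDA in THF removes a C11–H to give the kinetic lithium enolate with the tetralinyl group cis to the allyloxy oxygen, and O-silylation fixes it as the (E)-silyl ketene acetal 22, which undergoes a concerted suprafacial [3,3]-sigmatropic shift (Ireland–Claisen rearrangement of a secondary allylic ester) that forms C11–C12 and cleaves C14–O. No ring is closed; the six-membered array C11–C18–O–C14–C13–C12 exists only as a chair transition state. The new stereocentre C11 is controlled by the (R)-C14 carbinol: the chair that keeps the CH(CH3)CH2OTBS group equatorial, combined with the E ketene acetal, should give (S)-C11 and the E-C13=C14 alkene, after which C14 is no longer stereogenic. C1, C4 and C15 are spectators. The step needs E-selective enolisation, secured by LDA in THF without polar cosolvent and by the β-branched tetralinyl substituent, and a chair with equatorial carbinol substituent rather than a boat, secured by the bulk of the C15-branched group, which must also override any facial bias from the neighbouring C4 stereocentre. Silyl ester 23 is hydrolysed on work-up to acid 24.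

Step 15
Reactants: 24 (2S,4E,6S)-2-[(1S,4R)-5,6-bis(benzyloxy)-7-[(benzyloxy)carbonyl]-4-methyl-1,2,3,4-tetrahydronaphthalen-1-yl]-7-[(tert-butyldimethylsilyl)oxy]-6-methylhept-4-enoic acid
Product: 26 benzyl (5R,8S)-3,4-bis(benzyloxy)-8-[(2S,4E,6S)-7-[(tert-butyldimethylsilyl)oxy]-1-hydroxy-6-methylhept-4-en-2-yl]-5-methyl-5,6,7,8-tetrahydronaphthalene-2-carboxylate, via isobutyl carbonic mixed anhydride 25 (not isolated)
Conditions: i-BuOCOCl, N-methylmorpholine, THF, −15 °C; NaBH4, H2O, 0 °C
Reagents that add atoms: none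
Why: Activation as the mixed carbonic anhydride lets NaBH4 reduce only the C18 carboxyl to the hydroxymethyl group, leaving the aryl benzyl ester, the alkene and the C11 stereocentre untouched.

Step 16
Reactants: 26 benzyl (5R,8S)-3,4-bis(benzyloxy)-8-[(2S,4E,6S)-7-[(tert-butyldimethylsilyl)oxy]-1-hydroxy-6-methylhept-4-en-2-yl]-5-methyl-5,6,7,8-tetrahydronaphthalene-2-carboxylate
Product: 28 (5R,8S)-8-[(2S,6S)-1,7-dihydroxy-6-methylheptan-2-yl]-3,4-dihydroxy-5-methyl-5,6,7,8-tetrahydronaphthalene-2-carboxylic acid, via silyl ether 27 (not isolated)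
Conditions: H2 (1 atm), 10% Pd/C, THF–MeOH, rt; filter; 1 M HCl (aq)–THF, rt
Reagents that add atoms: none
Why: Heterogeneous hydrogenation saturates the C13=C14 alkene and hydrogenolyses the three benzyl groups, after which dilute acid cleaves the primary silyl ether; no stereocentre is created, and rapid saturation under H2 is expected to prevent alkene migration toward C15.

**Compound list**

1 | (S)-4-benzyl-3-propanoyl-1,3-oxazolidin-2-one | CCC(=O)N1[C@@H](Cc2ccccc2)COC1=O | starting material
2 | acrolein (prop-2-enal) | C=CC=O | starting material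
3 | Z-dibutylboron enolate of 1 | C/C=C(\OB(CCCC)CCCC)N1[C@@H](Cc2ccccc2)COC1=O | intermediate (not isolated)
4 | (S)-4-benzyl-3-[(2S,3R)-3-hydroxy-2-methylpent-4-enoyl]-1,3-oxazolidin-2-one | C=C[C@@H](O)[C@H](C)C(=O)N1[C@@H](Cc2ccccc2)COC1=O | intermediate
5 | (2R,3R)-2-methylpent-4-ene-1,3-diol | C=C[C@@H](O)[C@H](C)CO | intermediate
6 | (2R,3R)-1-[(tert-butyldimethylsilyl)oxy]-2-methylpent-4-en-3-ol | C=C[C@@H](O)[C@H](C)CO[Si](C)(C)C(C)(C)C | intermediate
7 | 1-(2,3-dihydroxyphenyl)ethan-1-one | CC(=O)c1cccc(O)c1O | starting material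
8 | 1-[2,3-bis(benzyloxy)phenyl]ethan-1-one | CC(=O)c1cccc(OCc2ccccc2)c1OCc1ccccc1 | intermediate
9 | (2-carboxyethyl)triphenylphosphonium bromide | OC(=O)CC[P+](c1ccccc1)(c1ccccc1)c1ccccc1.[Br-] | starting material
10 | sodium 3-(triphenyl-λ5-phosphanylidene)propanoate (carboxylate ylide) | [Na+].[O-]C(=O)CC=P(c1ccccc1)(c1ccccc1)c1ccccc1 | intermediate (not isolated)
11 | (E)-4-[2,3-bis(benzyloxy)phenyl]pent-3-enoic acid | C/C(=C\CC(=O)O)c1cccc(OCc2ccccc2)c1OCc1ccccc1 | intermediate
12 | (R)-4-[2,3-bis(benzyloxy)phenyl]pentanoic acid | OC(=O)CC[C@@H](C)c1cccc(OCc2ccccc2)c1OCc1ccccc1 | intermediate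
13 | (R)-4-[2,3-bis(benzyloxy)phenyl]pentanoyl chloride | ClC(=O)CC[C@@H](C)c1cccc(OCc2ccccc2)c1OCc1ccccc1 | intermediate (not isolated)
14 | (4R)-5,6-bis(benzyloxy)-4-methyl-3,4-dihydronaphthalen-1(2H)-one | O=C1CC[C@@H](C)c2c1ccc(OCc1ccccc1)c2OCc1ccccc1 | intermediate
15 | (4R)-5,6-bis(benzyloxy)-4-methyl-1,2,3,4-tetrahydronaphthalen-1-ol (C1 epimers) | OC1CC[C@@H](C)c2c1ccc(OCc1ccccc1)c2OCc1ccccc1 | intermediate
16 | tert-butyl[(1-tert-butoxyethenyl)oxy]dimethylsilane | C=C(OC(C)(C)C)O[Si](C)(C)C(C)(C)C | starting material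
17 | tert-butyl 2-[(1S,4R)-5,6-bis(benzyloxy)-4-methyl-1,2,3,4-tetrahydronaphthalen-1-yl]acetate | CC(C)(C)OC(=O)C[C@@H]1CC[C@@H](C)c2c1ccc(OCc1ccccc1)c2OCc1ccccc1 | intermediate
18 | tert-butyl 2-[(1S,4R)-5,6-bis(benzyloxy)-7-bromo-4-methyl-1,2,3,4-tetrahydronaphthalen-1-yl]acetate | CC(C)(C)OC(=O)C[C@@H]1CC[C@@H](C)c2c1cc(Br)c(OCc1ccccc1)c2OCc1ccccc1 | intermediate
19 | benzyl (5R,8S)-3,4-bis(benzyloxy)-8-(2-tert-butoxy-2-oxoethyl)-5-methyl-5,6,7,8-tetrahydronaphthalene-2-carboxylate | CC(C)(C)OC(=O)C[C@@H]1CC[C@@H](C)c2c1cc(C(=O)OCc1ccccc1)c(OCc1ccccc1)c2OCc1ccccc1 | intermediate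
20 | 2-[(1S,4R)-5,6-bis(benzyloxy)-7-[(benzyloxy)carbonyl]-4-methyl-1,2,3,4-tetrahydronaphthalen-1-yl]acetic acid | OC(=O)C[C@@H]1CC[C@@H](C)c2c1cc(C(=O)OCc1ccccc1)c(OCc1ccccc1)c2OCc1ccccc1 | intermediate
21 | (3R,4R)-5-[(tert-butyldimethylsilyl)oxy]-4-methylpent-1-en-3-yl 2-[(1S,4R)-5,6-bis(benzyloxy)-7-[(benzyloxy)carbonyl]-4-methyl-1,2,3,4-tetrahydronaphthalen-1-yl]acetate | C=C[C@@H](OC(=O)C[C@@H]1CC[C@@H](C)c2c1cc(C(=O)OCc1ccccc1)c(OCc1ccccc1)c2OCc1ccccc1)[C@H](C)CO[Si](C)(C)C(C)(C)C | intermediate
22 | (E)-O-trimethylsilyl ketene acetal of ester 21 (tetralinyl group cis to the allyloxy oxygen) | C[Si](C)(C)O/C(O[C@H](C=C)[C@H](C)CO[Si](C)(C)C(C)(C)C)=C/[C@@H]1CC[C@@H](C)c2c1cc(C(=O)OCc1ccccc1)c(OCc1ccccc1)c2OCc1ccccc1 | intermediate (not isolated)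
23 | trimethylsilyl ester of acid 24 | C[C@H](CO[Si](C)(C)C(C)(C)C)/C=C/C[C@H](C(=O)O[Si](C)(C)C)[C@@H]1CC[C@@H](C)c2c1cc(C(=O)OCc1ccccc1)c(OCc1ccccc1)c2OCc1ccccc1 | intermediate (not isolated)
24 | (2S,4E,6S)-2-[(1S,4R)-5,6-bis(benzyloxy)-7-[(benzyloxy)carbonyl]-4-methyl-1,2,3,4-tetrahydronaphthalen-1-yl]-7-[(tert-butyldimethylsilyl)oxy]-6-methylhept-4-enoic acid | C[C@H](CO[Si](C)(C)C(C)(C)C)/C=C/C[C@H](C(=O)O)[C@@H]1CC[C@@H](C)c2c1cc(C(=O)OCc1ccccc1)c(OCc1ccccc1)c2OCc1ccccc1 | intermediate
25 | isobutyl carbonic mixed anhydride of acid 24 | C[C@H](CO[Si](C)(C)C(C)(C)C)/C=C/C[C@H](C(=O)OC(=O)OCC(C)C)[C@@H]1CC[C@@H](C)c2c1cc(C(=O)OCc1ccccc1)c(OCc1ccccc1)c2OCc1ccccc1 | intermediate (not isolated)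
26 | benzyl (5R,8S)-3,4-bis(benzyloxy)-8-[(2S,4E,6S)-7-[(tert-butyldimethylsilyl)oxy]-1-hydroxy-6-methylhept-4-en-2-yl]-5-methyl-5,6,7,8-tetrahydronaphthalene-2-carboxylate | C[C@H](CO[Si](C)(C)C(C)(C)C)/C=C/C[C@H](CO)[C@@H]1CC[C@@H](C)c2c1cc(C(=O)OCc1ccccc1)c(OCc1ccccc1)c2OCc1ccccc1 | intermediate
27 | (5R,8S)-8-[(2S,6S)-7-[(tert-butyldimethylsilyl)oxy]-1-hydroxy-6-methylheptan-2-yl]-3,4-dihydroxy-5-methyl-5,6,7,8-tetrahydronaphthalene-2-carboxylic acid | C[C@H](CO[Si](C)(C)C(C)(C)C)CCC[C@H](CO)[C@@H]1CC[C@@H](C)c2c1cc(C(=O)O)c(O)c2O | intermediate (not isolated)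
28 | (5R,8S)-8-[(2S,6S)-1,7-dihydroxy-6-methylheptan-2-yl]-3,4-dihydroxy-5-methyl-5,6,7,8-tetrahydronaphthalene-2-carboxylic acid | C[C@H](CO)CCC[C@H](CO)[C@@H]1CC[C@@H](C)c2c1cc(C(=O)O)c(O)c2O | target

**Step count.** Total: 16 steps (3 to alcohol 6, 9 to acid 20, 4 after their union). Longest linear sequence: 13 steps (steps 4–16, from 7).

**Steps most likely to fail**

1. Step 14. Leakage of enolate geometry during deprotonation, or a competing transition state (boat, or chair with the carbinol substituent axial) favoured by a mismatched facial preference of the neighbouring C4 stereocentre, would erode the configuration at C11. The fallback replaces the rearrangement by an auxiliary-controlled enolate alkylation; it sets out from 20 and 6 and comes back to the route at 26. Acid 20 is activated with pivaloyl chloride/Et3N and acylates lithiated (S)-4-benzyl-1,3-oxazolidin-2-one (the auxiliary recovered in step 2) to give N-acyl oxazolidinone F1. Alcohol 6 is mesylated and treated with LiBr (SN2′ displacement and allylic equilibration to the primary bromide) to give (S,E)-allylic bromide F2. The sodium enolate of F1 (NaHMDS, THF, −78 °C) is alkylated by F2 on the face away from the auxiliary benzyl group to give alkylated imide F3 with (S)-C11. LiBH4/H2O in Et2O at 0 °C then removes the auxiliary reductively, in preference to the hindered aryl benzyl ester, and gives 26.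

2. Step 9. After ionisation the cation may lose a proton to the 1,2-dihydronaphthalene (E1), may be captured on the methyl-bearing face if the conformational bias is weaker than expected, and the Lewis acid may attack the tert-butyl ester. The fallback uses olefination followed by catalyst-controlled conjugate reduction; it sets out from 14 and comes back at 17. Ketone 14 undergoes Horner–Wadsworth–Emmons olefination with tert-butyl diethylphosphonoacetate (NaH, THF, reflux) to give E-alkylidene ester F4. Copper hydride conjugate reduction (Cu(OAc)2, DTBM-SEGPHOS enantiomer chosen for hydride delivery to the face that gives (S)-C4, polymethylhydrosiloxane, t-BuOH, toluene) then gives 17 under catalyst control.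

3. Step 6. The ortho-benzyloxy group twists the aryl ring out of conjugation with the alkene, so enantioface discrimination (and tolerance of residual Z isomer) may be poor and C1 would be set with low enantiomeric purity. The fallback is non-selective reduction followed by classical resolution; it sets out from 11 and comes back at 12. Acid 11 is hydrogenated with an achiral homogeneous catalyst ([Ir(cod)(PCy3)(py)]PF6, H2, CH2Cl2; benzyl ethers survive) to racemic acid F5. Crystallisation with enantiopure 1-phenylethylamine from EtOAc/EtOH should give the less soluble diastereomeric ammonium salt F6 of the (R)-acid (the amine enantiomer that crystallises with this acid is chosen by trial), and acidification returns 12.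

**Further compounds**

F1 | step 14 | benzyl (5R,8S)-8-{2-[(4S)-4-benzyl-2-oxo-1,3-oxazolidin-3-yl]-2-oxoethyl}-3,4-bis(benzyloxy)-5-methyl-5,6,7,8-tetrahydronaphthalene-2-carboxylate | O=C(C[C@@H]1CC[C@@H](C)c2c1cc(C(=O)OCc1ccccc1)c(OCc1ccccc1)c2OCc1ccccc1)N1[C@@H](Cc2ccccc2)COC1=O
F2 | step 14 | (S,E)-[(5-bromo-2-methylpent-3-en-1-yl)oxy](tert-butyl)dimethylsilane | BrC/C=C/[C@H](C)CO[Si](C)(C)C(C)(C)C
F3 | step 14 | benzyl (5R,8S)-8-[(2S,4E,6S)-1-[(4S)-4-benzyl-2-oxo-1,3-oxazolidin-3-yl]-7-[(tert-butyldimethylsilyl)oxy]-6-methyl-1-oxohept-4-en-2-yl]-3,4-bis(benzyloxy)-5-methyl-5,6,7,8-tetrahydronaphthalene-2-carboxylate | C[C@H](CO[Si](C)(C)C(C)(C)C)/C=C/C[C@H](C(=O)N1[C@@H](Cc2ccccc2)COC1=O)[C@@H]1CC[C@@H](C)c2c1cc(C(=O)OCc1ccccc1)c(OCc1ccccc1)c2OCc1ccccc1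
F4 | step 9 | tert-butyl (2E)-2-[(4R)-5,6-bis(benzyloxy)-4-methyl-3,4-dihydronaphthalen-1(2H)-ylidene]acetate | CC(C)(C)OC(=O)/C=C1\CC[C@@H](C)c2c1ccc(OCc1ccccc1)c2OCc1ccccc1
F5 | step 6 | rac-4-[2,3-bis(benzyloxy)phenyl]pentanoic acid | OC(=O)CCC(C)c1cccc(OCc2ccccc2)c1OCc1ccccc1
F6 | step 6 | 1-phenylethylammonium (R)-4-[2,3-bis(benzyloxy)phenyl]pentanoate (configuration of the amine not encoded in the SMILES) | [O-]C(=O)CC[C@@H](C)c1cccc(OCc2ccccc2)c1OCc1ccccc1.CC([NH3+])c1ccccc1
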